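**Retrosynthetic overview**

1. Numbering (longipinane): C1 ketone carbon, C2=C3 (methyl on C3), C4 and C11 bridgeheads, C5 and C10 the two one-carbon bridges, C6 gem-dimethyl carbon, C7 and C9 ester-bearing carbons, C8 CH2; rings: cyclobutane C4–C5–C11–C10, cyclohexenone C1–C2–C3–C4–C5–C11, seven-membered ring C5–C6–C7–C8–C9–C10–C11.
2. Last disconnection, C5–C6: a tertiary C6 radical, released from a C6–C7 epoxide, adds to the C5 tosylhydrazone of a bicyclo[3.1.1]heptan-6-one and N2 is lost; one operation closes the seven-membered ring, makes the quaternary C6, unveils the C7 oxygen and turns C5 into CH.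
3. Enabling feature: the cyclobutane C4–C5–C11–C10 is folded, so the C9–C8–C7–C6 arm on C10 (face away from the C1–C2–C3 bridge) hangs directly under C5; C5 lies between the bridgeheads C4 and C11, so its C=N can neither tautomerise nor eliminate and the new C5–H can only sit on the open face.
4. The bicyclic ketone comes from one intramolecular vinylketene–alkene [2+2] cycloaddition of an acyclic farnesoid acid whose carboxyl carbon is C5 (bonds C5–C11 and C4–C10), closing the cyclobutane and the six-membered ring together; a silyloxy stereocentre at C1 steers the face and is oxidised to the C1 ketone at the end.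
5. The acid is assembled from (2E)-4-acetoxy-2-methylbut-2-enal by Keck allylation and cross-metathesis (C9), a vinylogous Mukaiyama aldol reaction with a 3-methylbut-2-enoate dienolate (C1) and Shi epoxidation (C7); ring order: four- and six-membered rings in step 11, seven-membered ring in step 13.

Key step: step 13

Numbering remark: acyclic intermediates are numbered as dodecanoates; their C1, C2, C3, C4, C5, C6, C7, C8, C9, C10, C11 become C5, C4, C3, C2, C1, C11, C10, C9, C8, C7, C6 of the tricycle.

Assumption: each chiral catalyst is taken to follow its established sense of induction; the enantiomer named is the one expected to give the configuration drawn, and its antipode would be used if the sense proved opposite.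

**Route**

Step 1
Reactants: 1 (2E)-4-acetoxy-2-methylbut-2-enal
Product: 2 (2E,4R)-4-hydroxy-3-methylhepta-2,6-dien-1-yl acetate
Conditions: allylSnBu3, (R)-BINOL (10 mol %), Ti(OiPr)4 (10 mol %), 4 Å MS, CH2Cl2, −20 °C; aq. NaHCO3
Reagents that add atoms: allyltributylstannane, C=CC[Sn](CCCC)(CCCC)CCCC
Why: Keck asymmetric allylation, in which the (R)-BINOL–titanium Lewis acid should direct the allyl group to the Re face of the aldehyde in a 1,2-addition and so set the carbinol (future C9) as (R).

Step 2
Reactants: 2 (2E,4R)-4-hydroxy-3-methylhepta-2,6-dien-1-yl acetate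
Product: 3 (2E,4R)-4-hydroxy-3,7-dimethylocta-2,6-dien-1-yl acetate
Conditions: second-generation Grubbs catalyst RuCl2(=CHPh)(H2IMes)(PCy3) (5 mol %), 2-methyl-2-butene (excess), CH2Cl2, 40 °C
Reagents that add atoms: 2-methyl-2-butene, CC=C(C)C
Why: Olefin cross-metathesis of the terminal alkene with 2-methyl-2-butene should install the prenyl terminus while the trisubstituted allylic-acetate alkene stays inert, and no stereocentre is touched.

Step 3
Reactants: 3 (2E,4R)-4-hydroxy-3,7-dimethylocta-2,6-dien-1-yl acetate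
Product: 4 (2E,4R)-3,7-dimethyl-4-(triethylsilyloxy)octa-2,6-dien-1-yl acetate
Conditions: Et3SiCl, imidazole, DMF, 0 °C
Reagents that add atoms: chlorotriethylsilane, CC[Si](Cl)(CC)CC
Why: Imidazole-promoted silylation protects the secondary allylic alcohol as a triethylsilyl ether, which can later be removed in the presence of a tert-butyldimethylsilyl ether.

Step 4
Reactants: 4 (2E,4R)-3,7-dimethyl-4-(triethylsilyloxy)octa-2,6-dien-1-yl acetate
Product: 5 (2E,4R)-3,7-dimethyl-4-(triethylsilyloxy)octa-2,6-dien-1-ol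
Conditions: K2CO3 (cat.), MeOH, 0 °C
Reagents that add atoms: none
Why: Base-catalysed methanolysis (transesterification) should remove the primary acetate while the secondary triethylsilyl ether survives cold K2CO3 in methanol.

Step 5
Reactants: 5 (2E,4R)-3,7-dimethyl-4-(triethylsilyloxy)octa-2,6-dien-1-ol
Product: 6 (2E,4R)-3,7-dimethyl-4-(triethylsilyloxy)octa-2,6-dienal
Conditions: MnO2, CH2Cl2, rt
Reagents that add atoms: none
Why: MnO2 oxidises the primary allylic alcohol selectively to the (E)-enal and leaves the prenyl alkene and the silyl ether untouched.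

Step 6
Reactants: 7 methyl 3-methylbut-2-enoate
Product: 8 1-(tert-butyldimethylsilyloxy)-1-methoxy-3-methylbuta-1,3-diene
Conditions: LDA (LiN(iPr)2), THF, −78 °C; t-BuMe2SiCl, DMPU, −78 °C to rt
Reagents that add atoms: tert-butylchlorodimethylsilane, CC(C)(C)[Si](C)(C)Cl
Why: γ-Deprotonation of the enoate and O-silylation of the extended enolate should give the silyl dienol ether (vinylogous silyl ketene acetal) needed for the vinylogous aldol reaction.

Step 7
Reactants: 6 (2E,4R)-3,7-dimethyl-4-(triethylsilyloxy)octa-2,6-dienal; 8 1-(tert-butyldimethylsilyloxy)-1-methoxy-3-methylbuta-1,3-diene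
Product: 9 methyl (2E,5S,6E,8R)-5-hydroxy-3,7,11-trimethyl-8-(triethylsilyloxy)dodeca-2,6,10-trienoate
Conditions: SiCl4 (1.1 equiv), (S,S)-bisphosphoramide catalyst [pentane-1,5-diyl-linked bis(N-methylphosphoramide) of (S)-N,N'-dimethyl-1,1'-binaphthyl-2,2'-diamine] (5 mol %), iPr2NEt (10 mol %), CH2Cl2, −78 °C; sat. aq. NaHCO3
Reagents that add atoms: none
Why: Lewis-base-catalysed vinylogous Mukaiyama aldol reaction, in which the chiral phosphoramide-bound trichlorosilyl cation activates the enal and the dienol ether attacks through its γ-carbon in an open transition state, so that attack on the Si face should set the new carbinol (future C1) as (S) under catalyst control and give the (2E)-enoate.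

Step 8
Reactants: 9 methyl (2E,5S,6E,8R)-5-hydroxy-3,7,11-trimethyl-8-(triethylsilyloxy)dodeca-2,6,10-trienoate
Product: 10 methyl (2E,5S,6E,8R)-5-(tert-butyldimethylsilyloxy)-3,7,11-trimethyl-8-(triethylsilyloxy)dodeca-2,6,10-trienoate
Conditions: t-BuMe2SiOTf, 2,6-lutidine, CH2Cl2, −78 °C
Reagents that add atoms: tert-butyldimethylsilyl trifluoromethanesulfonate, CC(C)(C)[Si](C)(C)OS(=O)(=O)C(F)(F)F
Why: Silyl triflate with a hindered base silylates the secondary alcohol at low temperature, and the bulky silyloxy group so placed at the future C1 is the element that later controls the face of the cycloaddition.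

Step 9
Reactants: 10 methyl (2E,5S,6E,8R)-5-(tert-butyldimethylsilyloxy)-3,7,11-trimethyl-8-(triethylsilyloxy)dodeca-2,6,10-trienoate
Product: 11 methyl (2E,5S,6E,8R,10R)-5-(tert-butyldimethylsilyloxy)-10,11-epoxy-3,7,11-trimethyl-8-(triethylsilyloxy)dodeca-2,6-dienoate
Conditions: D-fructose-derived ketone catalyst (1,2:4,5-di-O-isopropylidene-β-D-erythro-2,3-hexodiulo-2,6-pyranose, 30 mol %), Oxone (2KHSO5·KHSO4·K2SO4), K2CO3, Bu4NHSO4 (cat.), MeCN/dimethoxymethane/aq. buffer pH 10.5, 0 °C
Reagents that add atoms: potassium peroxymonosulfate, [K+].[O-]S(=O)(=O)OO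
Why: Shi epoxidation, in which the electron-rich prenyl alkene should react in preference to the enoate and to the C6=C7 alkene flanked by two silyloxy carbons, and the spiro transition state of the chiral dioxirane should give the (10R)-epoxide (future C7–O) under catalyst control.

Step 10
Reactants: 11 methyl (2E,5S,6E,8R,10R)-5-(tert-butyldimethylsilyloxy)-10,11-epoxy-3,7,11-trimethyl-8-(triethylsilyloxy)dodeca-2,6-dienoate
Product: 12 (2E,5S,6E,8R,10R)-5-(tert-butyldimethylsilyloxy)-10,11-epoxy-3,7,11-trimethyl-8-(triethylsilyloxy)dodeca-2,6-dienoic acid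
Conditions: LiOH, THF/MeOH/H2O, rt; cold 0.5 M HCl to pH 4
Reagents that add atoms: lithium hydroxide, [Li+].[OH-]
Why: Saponification of the methyl ester, which the epoxide and both silyl ethers should tolerate, as they should the brief cold acidification.

Step 11
Reactants: 12 (2E,5S,6E,8R,10R)-5-(tert-butyldimethylsilyloxy)-10,11-epoxy-3,7,11-trimethyl-8-(triethylsilyloxy)dodeca-2,6-dienoic acid
Product: 15 (1S,4R,7R,9R,10R,11R)-1-(tert-butyldimethylsilyloxy)-6,7-epoxy-3-methylidene-9-(triethylsilyloxy)-5,6-secolongipinan-5-one, via acid chloride 13 (not isolated), via vinylketene 14 (not isolated)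
Conditions: 1-chloro-N,N,2-trimethylprop-1-en-1-amine, CH2Cl2, 0 °C; then slow addition to Et3N, toluene, 110 °C (0.005 M)
Reagents that add atoms: none
Why: Intramolecular vinylketene–alkene [2+2] cycloaddition of the type known for 3-methyl-2,6-dienoyl chlorides: Et3N removes a proton from the C3 methyl group cis to the acyl chloride, the ketene carbonyl carbon bonds to C6 and the α-carbon to the more substituted C7, suprafacial addition to the (6E)-alkene places the methyl of the new quaternary centre (C10) over the three-carbon bridge and the arm on the opposite face, and the face is chosen so that the C1 silyloxy group lies beside the carbonyl bridge and away from that methyl, which sets C4, C10 and C11.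

Step 12
Reactants: 15 (1S,4R,7R,9R,10R,11R)-1-(tert-butyldimethylsilyloxy)-6,7-epoxy-3-methylidene-9-(triethylsilyloxy)-5,6-secolongipinan-5-one
Product: 16 (1S,4R,7R,9R,10R,11S)-1-(tert-butyldimethylsilyloxy)-6,7-epoxy-3-methylidene-9-(triethylsilyloxy)-5,6-secolongipinan-5-one 4-methylbenzenesulfonylhydrazone
Conditions: TsNHNH2, 4 Å MS, MeOH/THF, rt
Reagents that add atoms: 4-methylbenzenesulfonohydrazide, NNS(=O)(=O)c1ccc(C)cc1
Why: Condensation of the strained, non-enolisable cyclobutanone with the sulfonyl hydrazide gives the tosylhydrazone under neutral conditions that spare the epoxide; no stereocentre is affected and the C=N geometry is irrelevant.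

Step 13
Reactants: 16 (1S,4R,7R,9R,10R,11S)-1-(tert-butyldimethylsilyloxy)-6,7-epoxy-3-methylidene-9-(triethylsilyloxy)-5,6-secolongipinan-5-one 4-methylbenzenesulfonylhydrazone
Product: 18 (1S,4R,5S,7R,9R,10R,11R)-1-(tert-butyldimethylsilyloxy)-3-methylidene-9-(triethylsilyloxy)longipinan-7-ol, via tosylhydrazide adduct 17 (not isolated)
Conditions: Cp2TiCl2 (1.2 equiv), Mn dust (4 equiv), 2,4,6-collidine·HCl (2.5 equiv), THF, rt, slow addition of 16; then K2CO3, MeOH, 60 °C
Reagents that add atoms: none
Why: Proposed new method: Cp2TiCl (trivalent titanium, formed from Cp2TiCl2 and Mn) should open the trisubstituted epoxide by single-electron transfer at the more substituted carbon (Nugent–RajanBabu opening) to give a tertiary C6 radical bearing the C7–O–Ti group, which adds to the C5 carbon of the tosylhydrazone; the hydrazinyl radical is reduced by a second Cp2TiCl and protonated (or expels the sulfonyl radical directly), and base then eliminates sulfinate so that the alkyldiazene loses N2 and leaves C5–H. The closest known reaction types are titanocene-mediated epoxide-opening radical cyclisations onto alkenes, carbonyl groups and nitriles, and the radical alkylation of sulfonylhydrazones and N-aziridinyl imines with loss of N2; their combination and this ring size are new. The seven-membered ring C5–C6–C7–C8–C9–C10–C11 closes in a 7-exo-trig addition to C=N that is geometrically close to a 6-exo closure because C10 and C5 are held 1,3-cis across the folded cyclobutane. C7 keeps the configuration of the epoxide because its C–O bond is never broken, C6 is not stereogenic, and the new C5 centre can only form with the C5–C6 bond on the face away from the three-carbon bridge (the arm on C10 reaches C5 from that face alone), so the hydrogen must enter on the opposite, open face. The step needs homolysis at C6 rather than C7 (secured by tertiary over secondary radical stability), attack on C=N rather than on the exocyclic alkene (secured by distance, the methylidene lying on the other side of the bicycle) and cyclisation faster than reduction or disproportionation of the radical (helped by the slow capture of tertiary radicals by Cp2TiCl and by slow addition). C5 has only bridgehead neighbours, so neither tautomerisation of the hydrazone nor β-elimination can compete.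

Step 14
Reactants: 18 (1S,4R,5S,7R,9R,10R,11R)-1-(tert-butyldimethylsilyloxy)-3-methylidene-9-(triethylsilyloxy)longipinan-7-ol
Product: 19 (1S,4R,5S,7R,9R,10R,11R)-1-(tert-butyldimethylsilyloxy)-3-methylidenelongipinane-7,9-diol
Conditions: PPTS (cat.), MeOH, 0 °C to rt
Reagents that add atoms: none
Why: Mild acid-catalysed methanolysis should remove the triethylsilyl ether selectively while the more hindered tert-butyldimethylsilyl ether at C1 survives.

Step 15
Reactants: 19 (1S,4R,5S,7R,9R,10R,11R)-1-(tert-butyldimethylsilyloxy)-3-methylidenelongipinane-7,9-diol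
Product: 20 (1S,4R,5S,7R,9R,10R,11R)-1-(tert-butyldimethylsilyloxy)-3-methylidenelongipinane-7,9-diyl bis(3-methylbut-2-enoate)
Conditions: 3-methylbut-2-enoic acid, 2,4,6-trichlorobenzoyl chloride, Et3N, THF, rt; then 19, DMAP, toluene, 60 °C
Reagents that add atoms: 3-methylbut-2-enoic acid, CC(C)=CC(=O)O
Why: Yamaguchi esterification, in which the mixed anhydride and DMAP should acylate both hindered secondary alcohols without base-induced deconjugation of the acyl group, the configurations at C7 and C9 being retained because no C–O bond at these carbons is broken.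

Step 16
Reactants: 20 (1S,4R,5S,7R,9R,10R,11R)-1-(tert-butyldimethylsilyloxy)-3-methylidenelongipinane-7,9-diyl bis(3-methylbut-2-enoate)
Product: 21 (1S,4R,5S,7R,9R,10R,11R)-1-hydroxy-3-methylidenelongipinane-7,9-diyl bis(3-methylbut-2-enoate)
Conditions: HF·pyridine, pyridine, THF, 0 °C to rt
Reagents that add atoms: none
Why: Buffered fluoride desilylation should free the C1 alcohol without cleaving or migrating the two esters.

Step 17
Reactants: 21 (1S,4R,5S,7R,9R,10R,11R)-1-hydroxy-3-methylidenelongipinane-7,9-diyl bis(3-methylbut-2-enoate)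
Product: 23 (4R,5S,7R,9R,10R,11R)-1-oxolongipin-2-ene-7,9-diyl bis(3-methylbut-2-enoate), via exo-methylene ketone 22 (not isolated)
Conditions: Dess–Martin periodinane, pyridine, CH2Cl2, rt; then DBU (cat.), CH2Cl2, rt
Reagents that add atoms: none
Why: Dess–Martin oxidation gives the β,γ-unsaturated ketone, and base-mediated isomerisation through the C2 dienolate should move the exocyclic double bond into conjugation (C2=C3) to the thermodynamically favoured verbenone-type enone, C11 being a bridgehead that cannot epimerise.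

**Compound list**

1 | (2E)-4-acetoxy-2-methylbut-2-enal | CC(=O)OC/C=C(C)/C=O | starting material
2 | (2E,4R)-4-hydroxy-3-methylhepta-2,6-dien-1-yl acetate | CC(=O)OC/C=C(C)/[C@H](O)CC=C | intermediate
3 | (2E,4R)-4-hydroxy-3,7-dimethylocta-2,6-dien-1-yl acetate | CC(=O)OC/C=C(C)/[C@H](O)CC=C(C)C | intermediate
4 | (2E,4R)-3,7-dimethyl-4-(triethylsilyloxy)octa-2,6-dien-1-yl acetate | CC(=O)OC/C=C(C)/[C@H](O[Si](CC)(CC)CC)CC=C(C)C | intermediate
5 | (2E,4R)-3,7-dimethyl-4-(triethylsilyloxy)octa-2,6-dien-1-ol | OC/C=C(C)/[C@H](O[Si](CC)(CC)CC)CC=C(C)C | intermediate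
6 | (2E,4R)-3,7-dimethyl-4-(triethylsilyloxy)octa-2,6-dienal | O=C/C=C(C)/[C@H](O[Si](CC)(CC)CC)CC=C(C)C | intermediate
7 | methyl 3-methylbut-2-enoate | COC(=O)C=C(C)C | starting material
8 | 1-(tert-butyldimethylsilyloxy)-1-methoxy-3-methylbuta-1,3-diene | COC(O[Si](C)(C)C(C)(C)C)=CC(C)=C | intermediate
9 | methyl (2E,5S,6E,8R)-5-hydroxy-3,7,11-trimethyl-8-(triethylsilyloxy)dodeca-2,6,10-trienoate | COC(=O)/C=C(C)/C[C@H](O)/C=C(C)/[C@H](O[Si](CC)(CC)CC)CC=C(C)C | intermediate
10 | methyl (2E,5S,6E,8R)-5-(tert-butyldimethylsilyloxy)-3,7,11-trimethyl-8-(triethylsilyloxy)dodeca-2,6,10-trienoate | COC(=O)/C=C(C)/C[C@H](O[Si](C)(C)C(C)(C)C)/C=C(C)/[C@H](O[Si](CC)(CC)CC)CC=C(C)C | intermediate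
11 | methyl (2E,5S,6E,8R,10R)-5-(tert-butyldimethylsilyloxy)-10,11-epoxy-3,7,11-trimethyl-8-(triethylsilyloxy)dodeca-2,6-dienoate | COC(=O)/C=C(C)/C[C@H](O[Si](C)(C)C(C)(C)C)/C=C(C)/[C@H](O[Si](CC)(CC)CC)C[C@H]1OC1(C)C | intermediate
12 | (2E,5S,6E,8R,10R)-5-(tert-butyldimethylsilyloxy)-10,11-epoxy-3,7,11-trimethyl-8-(triethylsilyloxy)dodeca-2,6-dienoic acid | OC(=O)/C=C(C)/C[C@H](O[Si](C)(C)C(C)(C)C)/C=C(C)/[C@H](O[Si](CC)(CC)CC)C[C@H]1OC1(C)C | intermediate
13 | acid chloride of 12 | ClC(=O)/C=C(C)/C[C@H](O[Si](C)(C)C(C)(C)C)/C=C(C)/[C@H](O[Si](CC)(CC)CC)C[C@H]1OC1(C)C | intermediate (not isolated)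
14 | (5S,6E,8R,10R)-5-(tert-butyldimethylsilyloxy)-10,11-epoxy-7,11-dimethyl-3-methylidene-8-(triethylsilyloxy)dodeca-1,6-dien-1-one (vinylketene) | O=C=CC(=C)C[C@H](O[Si](C)(C)C(C)(C)C)/C=C(C)/[C@H](O[Si](CC)(CC)CC)C[C@H]1OC1(C)C | intermediate (not isolated)
15 | (1S,4R,7R,9R,10R,11R)-1-(tert-butyldimethylsilyloxy)-6,7-epoxy-3-methylidene-9-(triethylsilyloxy)-5,6-secolongipinan-5-one (bicyclo[3.1.1]heptan-6-one; arm on C10 on the face away from the C1–C3 bridge; silyloxy group on the side of the C5 bridge) | CC1(C)O[C@@H]1C[C@@H](O[Si](CC)(CC)CC)[C@@]2(C)[C@@H]3[C@@H](O[Si](C)(C)C(C)(C)C)CC(=C)[C@H]2C3=O | intermediate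
16 | 4-methylbenzenesulfonylhydrazone of 15 at C5 | CC1(C)O[C@@H]1C[C@@H](O[Si](CC)(CC)CC)[C@@]2(C)[C@@H]3[C@@H](O[Si](C)(C)C(C)(C)C)CC(=C)[C@H]2C3=NNS(=O)(=O)c1ccc(C)cc1 | intermediate
17 | 1-(tert-butyldimethylsilyloxy)-3-methylidene-5-[2-(4-methylbenzenesulfonyl)hydrazin-1-yl]-9-(triethylsilyloxy)longipinan-7-ol (nitrogen on C5 on the face of the C1–C3 bridge) | O[C@@H]1C[C@@H](O[Si](CC)(CC)CC)[C@@]2(C)[C@@H]3[C@@H](O[Si](C)(C)C(C)(C)C)CC(=C)[C@H]2[C@]3(NNS(=O)(=O)c4ccc(C)cc4)C1(C)C | intermediate (not isolated)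
18 | (1S,4R,5S,7R,9R,10R,11R)-1-(tert-butyldimethylsilyloxy)-3-methylidene-9-(triethylsilyloxy)longipinan-7-ol | O[C@@H]1C[C@@H](O[Si](CC)(CC)CC)[C@@]2(C)[C@@H]3[C@@H](O[Si](C)(C)C(C)(C)C)CC(=C)[C@H]2[C@@H]3C1(C)C | intermediate
19 | (1S,4R,5S,7R,9R,10R,11R)-1-(tert-butyldimethylsilyloxy)-3-methylidenelongipinane-7,9-diol | O[C@@H]1C[C@@H](O)[C@@]2(C)[C@@H]3[C@@H](O[Si](C)(C)C(C)(C)C)CC(=C)[C@H]2[C@@H]3C1(C)C | intermediate
20 | (1S,4R,5S,7R,9R,10R,11R)-1-(tert-butyldimethylsilyloxy)-3-methylidenelongipinane-7,9-diyl bis(3-methylbut-2-enoate) | CC(C)=CC(=O)O[C@@H]1C[C@@H](OC(=O)C=C(C)C)[C@@]2(C)[C@@H]3[C@@H](O[Si](C)(C)C(C)(C)C)CC(=C)[C@H]2[C@@H]3C1(C)C | intermediate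
21 | (1S,4R,5S,7R,9R,10R,11R)-1-hydroxy-3-methylidenelongipinane-7,9-diyl bis(3-methylbut-2-enoate) | CC(C)=CC(=O)O[C@@H]1C[C@@H](OC(=O)C=C(C)C)[C@@]2(C)[C@@H]3[C@@H](O)CC(=C)[C@H]2[C@@H]3C1(C)C | intermediate
22 | (4R,5S,7R,9R,10R,11R)-3-methylidene-1-oxolongipinane-7,9-diyl bis(3-methylbut-2-enoate) | CC(C)=CC(=O)O[C@@H]1C[C@@H](OC(=O)C=C(C)C)[C@@]2(C)[C@@H]3C(=O)CC(=C)[C@H]2[C@@H]3C1(C)C | intermediate (not isolated)
23 | (4R,5S,7R,9R,10R,11R)-1-oxolongipin-2-ene-7,9-diyl bis(3-methylbut-2-enoate), CNP0105062.1 | CC(C)=CC(=O)O[C@@H]1C[C@@H](OC(=O)C=C(C)C)[C@@]2(C)[C@@H]3C(=O)C=C(C)[C@H]2[C@@H]3C1(C)C | target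

**Step count and risks**

Total step count: 17. Longest linear sequence: 16 steps (steps 1–5 and 7–17, from 1 to 23).

Steps most likely to fail:

Step 13 (Proposed new method). The tertiary C6 radical may be reduced, or may lose a β-hydrogen to give the isopropenyl carbinol, before it reaches C5; the hindered sulfonylhydrazone may also be too slow an acceptor under titanium mediation. Fallback with known chemistry, setting out from 15 and returning at 19: 15 is treated with Cp2TiCl (Cp2TiCl2, Mn, THF) so that the tertiary radical is captured by the C5 ketone itself, the known titanocene-mediated cyclisation of epoxy ketones, giving after hydrolysis of the titanium alkoxides the 5,7-diol F1. The secondary C7 alcohol is silylated selectively (Et3SiOTf, 2,6-lutidine, −78 °C) to the bis(triethylsilyl) ether F2. The tertiary C5 alcohol is converted (KH, CS2, then MeI) into the S-methyl xanthate F3, which cannot undergo syn-elimination because C4 and C11 are bridgeheads and C6 bears no hydrogen. Barton–McCombie reduction (Bu3SnH, AIBN, toluene, 90 °C) gives the deoxygenated tricycle F4, the hydrogen entering C5 on the only open face, and PPTS in methanol removes both triethylsilyl groups to give 19.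

Step 11. Removal of a C4 proton instead of a proton of the C3 methyl group would give vinylketene isomers that cannot cyclise and that dimerise; face selection by the C5 silyloxy group may also be incomplete. Fallback, setting out from 11 and returning at 15: the ester 11 is deconjugated (LDA, DMPU, THF, −78 °C, then kinetic protonation with AcOH) to the 3-methylidene ester F5 and saponified (LiOH) to the 3-methylidene acid F6. With 1-chloro-N,N,2-trimethylprop-1-en-1-amine this gives the 3-methylidene acid chloride F7, which on slow addition to Et3N in toluene at 80 °C loses HCl at its α-CH2 group, an unambiguous α-dehydrochlorination, to give the same vinylketene 14 and from it 15.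

Step 7. Attack through the α-carbon of the dienol ether, or formation of the (2Z)-ester followed by lactonisation onto the new hydroxyl group, would divert material, and facial control on the β,β-disubstituted enal may be incomplete. Fallback, setting out from 6 and returning at 10: a boron-mediated aldol reaction of acetone (chlorodiisopinocampheylborane of the enantiomer that directs attack to the Si face, Et3N, Et2O, −78 °C, then 6; H2O2 work-up) gives the β-hydroxy ketone F8. Silylation (t-BuMe2SiOTf, 2,6-lutidine) gives the silyl ether F9, and a Horner–Wadsworth–Emmons reaction with trimethyl phosphonoacetate (NaH, THF) gives 10 after separation of the minor (2Z)-isomer.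

Further compounds
F1 | step 13 | (1S,4R,7R,9R,10R,11R)-1-(tert-butyldimethylsilyloxy)-3-methylidene-9-(triethylsilyloxy)longipinane-5,7-diol | O[C@@H]1C[C@@H](O[Si](CC)(CC)CC)[C@@]2(C)[C@@H]3[C@@H](O[Si](C)(C)C(C)(C)C)CC(=C)[C@H]2[C@]3(O)C1(C)C
F2 | step 13 | 1-(tert-butyldimethylsilyloxy)-3-methylidene-7,9-bis(triethylsilyloxy)longipinan-5-ol | CC[Si](CC)(CC)O[C@@H]1C[C@@H](O[Si](CC)(CC)CC)[C@@]2(C)[C@@H]3[C@@H](O[Si](C)(C)C(C)(C)C)CC(=C)[C@H]2[C@]3(O)C1(C)C
F3 | step 13 | O-[1-(tert-butyldimethylsilyloxy)-3-methylidene-7,9-bis(triethylsilyloxy)longipinan-5-yl] S-methyl dithiocarbonate | CC[Si](CC)(CC)O[C@@H]1C[C@@H](O[Si](CC)(CC)CC)[C@@]2(C)[C@@H]3[C@@H](O[Si](C)(C)C(C)(C)C)CC(=C)[C@H]2[C@]3(OC(=S)SC)C1(C)C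
F4 | step 13 | (1S,4R,5S,7R,9R,10R,11R)-1-(tert-butyldimethylsilyloxy)-3-methylidene-7,9-bis(triethylsilyloxy)longipinane | CC[Si](CC)(CC)O[C@@H]1C[C@@H](O[Si](CC)(CC)CC)[C@@]2(C)[C@@H]3[C@@H](O[Si](C)(C)C(C)(C)C)CC(=C)[C@H]2[C@@H]3C1(C)C
F5 | step 11 | methyl (5S,6E,8R,10R)-5-(tert-butyldimethylsilyloxy)-10,11-epoxy-7,11-dimethyl-3-methylidene-8-(triethylsilyloxy)dodec-6-enoate | COC(=O)CC(=C)C[C@H](O[Si](C)(C)C(C)(C)C)/C=C(C)/[C@H](O[Si](CC)(CC)CC)C[C@H]1OC1(C)C
F6 | step 11 | (5S,6E,8R,10R)-5-(tert-butyldimethylsilyloxy)-10,11-epoxy-7,11-dimethyl-3-methylidene-8-(triethylsilyloxy)dodec-6-enoic acid | OC(=O)CC(=C)C[C@H](O[Si](C)(C)C(C)(C)C)/C=C(C)/[C@H](O[Si](CC)(CC)CC)C[C@H]1OC1(C)C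
F7 | step 11 | (5S,6E,8R,10R)-5-(tert-butyldimethylsilyloxy)-10,11-epoxy-7,11-dimethyl-3-methylidene-8-(triethylsilyloxy)dodec-6-enoyl chloride | ClC(=O)CC(=C)C[C@H](O[Si](C)(C)C(C)(C)C)/C=C(C)/[C@H](O[Si](CC)(CC)CC)C[C@H]1OC1(C)C
F8 | step 7 | (4S,5E,7R)-4-hydroxy-6,10-dimethyl-7-(triethylsilyloxy)undeca-5,9-dien-2-one | CC(=O)C[C@H](O)/C=C(C)/[C@H](O[Si](CC)(CC)CC)CC=C(C)C
F9 | step 7 | (4S,5E,7R)-4-(tert-butyldimethylsilyloxy)-6,10-dimethyl-7-(triethylsilyloxy)undeca-5,9-dien-2-one | CC(=O)C[C@H](O[Si](C)(C)C(C)(C)C)/C=C(C)/[C@H](O[Si](CC)(CC)CC)CC=C(C)C
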